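**Plan**

1. Retrosynthesis: the C13–C14 and O15–C12 bonds of the oxolane are cut in one operation, which also opens the 14-membered carbocycle and leads to the acyclic epoxy diene 16, an isomer of the target. The chain is then cut at C11–C12 (Heck), C10=C11 (Wittig), C8–C9 (pyruvate aldol) and C7–C8 (MeLi), back to (S)-citronellic acid, methyl pyruvate and 3-methylbutan-2-one.
2. Enabling feature: in the oxolane ring O15–C1–C14–C13–C12, C1 is quaternary and C12 carries the C10=C11 vinyl group. O15–C1–C14 is therefore a 2,2-disubstituted epoxide in disguise, and C13–C12(–C11=C10) is the terminus of a 2-isopropyl-1,3-diene. A C14 radical adding to C13 leaves a C12–C11–C10 allyl unit onto which O15 closes.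
3. Forward: the chain grows from C7 to C13 on the citronellic acid backbone. A C1–C2 trisubstituted epoxide carries the latent C2 carbinol and C1=C14 alkene through seven steps. The carbocycle and the oxolane form together in the last step.
4. Stereochemistry: C5 comes from (S)-citronellic acid, C2 from the Shi epoxidation, C9 from the copper bis(oxazoline) pyruvate aldol, and C1 from the matched Sharpless epoxidation of the C2 carbinol. C12 is set in the key step by the cis-bridging demand of the bicycle, and the (10E) alkene by the Heck reaction.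

Key step: step 13

Remark: the target numbering (C1–C14 and O15 of the 15-oxabicyclo[10.2.1]pentadecane name) is used for every intermediate. C7 in 7, 8, 9 and 12 and the lactol carbon C10 in 7 and 8 are carried as epimer mixtures, which are erased in steps 6 and 9.

**Route**

Step 1
Reactants: 1 (S)-citronellic acid, (3S)-3,7-dimethyloct-6-enoic acid
Product: 2 (4S)-4,8-dimethylnon-7-en-2-one
Conditions: MeLi (2.2 equiv), Et2O, 0 °C to rt; inverse quench into cold aq. HCl
Reagents that add atoms: methyllithium, [Li]C
Why: Addition of the organolithium to the lithium carboxylate stops at the dilithium gem-diolate, which gives the methyl ketone only on work-up (carboxylic acid to methyl ketone with two equivalents of RLi), and C5 is not touched.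

Step 2
Reactants: 2 (4S)-4,8-dimethylnon-7-en-2-one
Product: 3 (4S)-6-[(2R)-3,3-dimethyloxiran-2-yl]-4-methylhexan-2-one
Conditions: D-fructose-derived Shi ketone (30 mol%), KHSO5 (as Oxone, 2KHSO5·KHSO4·K2SO4), K2CO3, Bu4NHSO4, MeCN/dimethoxymethane, aq. Na2B4O7/EDTA buffer (pH 10.5), 0 °C
Reagents that add atoms: potassium peroxymonosulfate, [K+].[O-]S(=O)(=O)OO
Why: Shi asymmetric epoxidation of the trisubstituted alkene by the chiral dioxirane through the spiro transition state should set C2 as R under catalyst control, and the saturated ketone is inert under these conditions.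

Step 3
Reactants: 3 (4S)-6-[(2R)-3,3-dimethyloxiran-2-yl]-4-methylhexan-2-one
Product: 4 {[(4S)-6-[(2R)-3,3-dimethyloxiran-2-yl]-4-methylhex-1-en-2-yl]oxy}trimethylsilane
Conditions: LiN(i-Pr)2 (1.1 equiv), TMSCl (1.3 equiv, present from the start), THF, −78 °C; Et3N, pentane, filtration
Reagents that add atoms: chlorotrimethylsilane, C[Si](C)(C)Cl
Why: Kinetic enolization with internal silyl quench removes a proton of the C8 methyl group in preference to the β-branched C6 methylene and gives the terminal silyl enol ether, while the trisubstituted epoxide does not react with the amide base at −78 °C.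

Step 4
Reactants: 4 {[(4S)-6-[(2R)-3,3-dimethyloxiran-2-yl]-4-methylhex-1-en-2-yl]oxy}trimethylsilane; 5 methyl pyruvate
Product: 6 methyl (2R,6S)-8-[(2R)-3,3-dimethyloxiran-2-yl]-2,6-dimethyl-4-oxo-2-[(trimethylsilyl)oxy]octanoate
Conditions: [Cu((R,R)-t-Bu-box)](OTf)2 (10 mol%, from Cu(OTf)2 and 2,2'-(propane-2,2-diyl)bis[(4R)-4-tert-butyl-4,5-dihydrooxazole]), THF, −78 °C; non-aqueous work-up over Et3N-deactivated silica
Reagents that add atoms: none
Why: In this catalytic enantioselective Mukaiyama aldol addition to a pyruvate ester, the pyruvate is held as a five-membered chelate on the square-planar divalent copper bis(oxazoline) complex and one tert-butyl group shields one face of the ketone, so the (R,R)-ligand should give the (9R) tertiary silyl ether independently of the remote C2 and C5 centers.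

Step 5
Reactants: 6 methyl (2R,6S)-8-[(2R)-3,3-dimethyloxiran-2-yl]-2,6-dimethyl-4-oxo-2-[(trimethylsilyl)oxy]octanoate
Product: 8 (3R)-5-{(2S)-4-[(2R)-3,3-dimethyloxiran-2-yl]-2-methylbutyl}-3-methyloxolane-2,3-diol (lactol; C7/C10 epimers), via silylated lactol 7 (not isolated)
Conditions: i-Bu2AlH (3.0 equiv), CH2Cl2, −78 °C; aq. KNaC4H4O6; then K2CO3, MeOH, 0 °C to rt
Reagents that add atoms: none
Why: The aluminium hydride reduces the C7 ketone and stops the α-silyloxy ester at the chelated aluminium hemiacetal (partial ester reduction), so work-up gives the five-membered lactol, and mild methanolysis then removes the tertiary silyl ether before a C7 alkoxide could trigger silyl migration in step 6.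

Step 6
Reactants: 8 (3R)-5-{(2S)-4-[(2R)-3,3-dimethyloxiran-2-yl]-2-methylbutyl}-3-methyloxolane-2,3-diol
Product: 9 (3R,7S)-9-[(2R)-3,3-dimethyloxiran-2-yl]-3,7-dimethylnon-1-ene-3,5-diol (C7 epimers in target numbering)
Conditions: Ph3PCH3Br (4.0 equiv), KOt-Bu (3.8 equiv), THF, 0 °C to rt
Reagents that add atoms: methyltriphenylphosphonium bromide, C[P+](c1ccccc1)(c1ccccc1)c1ccccc1.[Br-]
Why: Wittig methylenation of the lactol through its open hydroxy aldehyde form (excess ylide takes up the hydroxyl protons) gives the vinyl carbinol, and the quaternary C9 next to the aldehyde cannot epimerize.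

Step 7
Reactants: 10 3-methylbutan-2-one
Product: 11 3-methylbut-1-en-2-yl trifluoromethanesulfonate
Conditions: LiN(i-Pr)2, THF, −78 °C; then PhNTf2, −78 to 0 °C
Reagents that add atoms: N-phenylbis(trifluoromethanesulfonimide), O=S(=O)(N(c1ccccc1)S(=O)(=O)C(F)(F)F)C(F)(F)F
Why: Kinetic enolization at the methyl group followed by O-sulfonylation (standard enol triflate synthesis) gives the less substituted alkenyl triflate that holds C12, C13 and the isopropyl group.

Step 8
Reactants: 9 (3R,7S)-9-[(2R)-3,3-dimethyloxiran-2-yl]-3,7-dimethylnon-1-ene-3,5-diol; 11 3-methylbut-1-en-2-yl trifluoromethanesulfonate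
Product: 12 (3E,5R,9S)-11-[(2R)-3,3-dimethyloxiran-2-yl]-5,9-dimethyl-2-(propan-2-yl)undeca-1,3-diene-5,7-diol (C7 epimers in target numbering)
Conditions: Pd(OAc)2 (5 mol%), PPh3 (10 mol%), Et3N, LiCl, DMF, 60 °C
Reagents that add atoms: none
Why: In this Mizoroki–Heck coupling the alkenyl palladium adds to the unhindered terminal carbon C11 of the tertiary allylic alcohol, and because C9 is quaternary the syn β-hydride elimination can only give the conjugated (10E)-diene.

Step 9
Reactants: 12 (3E,5R,9S)-11-[(2R)-3,3-dimethyloxiran-2-yl]-5,9-dimethyl-2-(propan-2-yl)undeca-1,3-diene-5,7-diol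
Product: 13 (3S,7R,8E)-1-[(2R)-3,3-dimethyloxiran-2-yl]-7-hydroxy-3,7-dimethyl-10-(propan-2-yl)undeca-8,10-dien-5-one
Conditions: Dess–Martin periodinane, NaHCO3, CH2Cl2, 0 °C to rt
Reagents that add atoms: none
Why: Dess–Martin oxidation converts both epimers of the secondary C7 alcohol into the ketone under neutral conditions, while the tertiary C9 alcohol, the diene and the epoxide are not oxidized by this reagent.

Step 10
Reactants: 13 (3S,7R,8E)-1-[(2R)-3,3-dimethyloxiran-2-yl]-7-hydroxy-3,7-dimethyl-10-(propan-2-yl)undeca-8,10-dien-5-one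
Product: 14 (3E,5R,9S,12R)-5,12-dihydroxy-5,9,13-trimethyl-2-(propan-2-yl)tetradeca-1,3,13-trien-7-one
Conditions: Cp2TiCl2 (2.5 equiv), Mn dust, THF, rt
Reagents that add atoms: none
Why: In this titanocene-mediated isomerization of an epoxide to an allylic alcohol, Cp2TiCl (trivalent titanium) opens the epoxide homolytically to the tertiary C1 radical, and a second titanium centre with β-hydride elimination from a methyl group gives the isopropenyl carbinol; the C2–O bond is never broken, so C2 stays R.

Step 11
Reactants: 14 (3E,5R,9S,12R)-5,12-dihydroxy-5,9,13-trimethyl-2-(propan-2-yl)tetradeca-1,3,13-trien-7-one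
Product: 15 (3E,5R,9S,12R)-5,12-dihydroxy-5,9-dimethyl-12-[(2S)-2-methyloxiran-2-yl]-2-(propan-2-yl)dodeca-1,3-dien-7-one
Conditions: Ti(Oi-Pr)4 (0.2 equiv), D-(−)-diisopropyl tartrate (0.25 equiv), t-BuOOH (2 equiv), 4 Å MS, CH2Cl2, −20 °C
Reagents that add atoms: tert-butyl hydroperoxide, CC(C)(C)OO
Why: Sharpless asymmetric epoxidation of the (R)-configured secondary allylic alcohol in its matched, fast-reacting pairing with the D-tartrate delivers oxygen to C1=C14 in the erythro sense (C1 becomes S), the same sense as the intrinsic hydroxyl-directed preference of 2-substituted allylic alcohols, while the tertiary C9 allylic alcohol is a poor substrate for the titanium tartrate system.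

Step 12
Reactants: 15 (3E,5R,9S,12R)-5,12-dihydroxy-5,9-dimethyl-12-[(2S)-2-methyloxiran-2-yl]-2-(propan-2-yl)dodeca-1,3-dien-7-one
Product: 16 (1R,4S,8R,9E)-8-hydroxy-4,8-dimethyl-1-[(2S)-2-methyloxiran-2-yl]-6-oxo-11-(propan-2-yl)dodeca-9,11-dien-1-yl acetate
Conditions: Ac2O, pyridine, DMAP (5 mol%), CH2Cl2, 0 °C
Reagents that add atoms: acetic anhydride, CC(=O)OC(C)=O
Why: Nucleophile-catalysed acylation esterifies the secondary C2 alcohol, and the tertiary C9 alcohol does not react at 0 °C.

Step 13
Reactants: 16 (1R,4S,8R,9E)-8-hydroxy-4,8-dimethyl-1-[(2S)-2-methyloxiran-2-yl]-6-oxo-11-(propan-2-yl)dodeca-9,11-dien-1-yl acetate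
Product: 18 (1S,2R,5S,9R,10E,12S)-9-hydroxy-1,5,9-trimethyl-7-oxo-12-(propan-2-yl)-15-oxabicyclo[10.2.1]pentadec-10-en-2-yl acetate (target), via iodohydrin 17 (not isolated)
Conditions: Pd(OAc)2 (10 mol%), Xantphos (20 mol%), Et3N·HI (30 mol%), MeCN/PhCF3 (1:4), 2 mM, blue LEDs (450 nm), 30 °C
Reagents that add atoms: none
Why: Proposed new method: triethylammonium iodide opens the 2,2-disubstituted epoxide at its CH2 carbon C14 to iodohydrin 17, the photoexcited zerovalent palladium–Xantphos complex abstracts the iodine atom to give a monovalent palladium iodide and the primary C14 radical, this radical adds to the diene terminus C13, the C12–C11–C10 allyl radical is captured as an η3-allyl complex of divalent palladium, and the C1 hydroxyl attacks C12 to release the target, zerovalent palladium and HI, so that palladium and iodide both turn over and the step is a net isomerization. The closest known reaction types are the visible-light palladium-catalysed 1,2-carbofunctionalization of 1,3-dienes with alkyl iodides, the Larock heteroannulation of 1,3-dienes and the iodide-relay opening of epoxides in cross-electrophile coupling; what is new is their combination in a ring-forming (3+2) sense with an sp3 O–C–C unit. The 14-membered carbocycle closes by 14-endo-trig radical addition at high dilution, and the oxolane closes by 5-exo attack of O15 on the nearer allyl terminus. The new stereocenter C12 is controlled by C1 through the ring: only the cis-bridged 15-oxabicyclo[10.2.1] skeleton can form across the ten-atom C2–C11 bridge, the two allyl faces can interconvert before C–O bond formation, the isopropyl group therefore ends cis to the C1 methyl group, and the syn-allyl geometry keeps C10=C11 as E. The step needs C–C bond formation at C13 ahead of reduction or 1,5-hydrogen transfer of the radical, and C–O bond formation at C12 by O15 and not at C10 or by the C9 hydroxyl. The first is favoured by the high radical affinity of the diene and by the quaternary C1, which rules out β-hydride elimination; the second by the five-membered ring, since attack at C10 would give a seven-membered ether and the C9 hydroxyl could only form an oxetane or, from the anti-allyl, a dihydrofuran.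

**Compound list**

1 | (S)-citronellic acid, (3S)-3,7-dimethyloct-6-enoic acid | CC(C)=CCC[C@H](C)CC(=O)O | starting material
2 | (4S)-4,8-dimethylnon-7-en-2-one | CC(C)=CCC[C@H](C)CC(C)=O | intermediate
3 | (4S)-6-[(2R)-3,3-dimethyloxiran-2-yl]-4-methylhexan-2-one | CC1(C)O[C@@H]1CC[C@H](C)CC(C)=O | intermediate
4 | {[(4S)-6-[(2R)-3,3-dimethyloxiran-2-yl]-4-methylhex-1-en-2-yl]oxy}trimethylsilane | CC1(C)O[C@@H]1CC[C@H](C)CC(=C)O[Si](C)(C)C | intermediate
5 | methyl pyruvate (methyl 2-oxopropanoate) | CC(=O)C(=O)OC | starting material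
6 | methyl (2R,6S)-8-[(2R)-3,3-dimethyloxiran-2-yl]-2,6-dimethyl-4-oxo-2-[(trimethylsilyl)oxy]octanoate | CC1(C)O[C@@H]1CC[C@H](C)CC(=O)C[C@@](C)(O[Si](C)(C)C)C(=O)OC | intermediate
7 | (3R)-5-{(2S)-4-[(2R)-3,3-dimethyloxiran-2-yl]-2-methylbutyl}-3-methyl-3-[(trimethylsilyl)oxy]oxolan-2-ol (silylated lactol, epimers at the two ring carbons next to oxygen) | CC1(C)O[C@@H]1CC[C@H](C)CC2C[C@@](C)(O[Si](C)(C)C)C(O)O2 | intermediate
8 | (3R)-5-{(2S)-4-[(2R)-3,3-dimethyloxiran-2-yl]-2-methylbutyl}-3-methyloxolane-2,3-diol (lactol, epimers at the two ring carbons next to oxygen) | CC1(C)O[C@@H]1CC[C@H](C)CC2C[C@@](C)(O)C(O)O2 | intermediate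
9 | (3R,7S)-9-[(2R)-3,3-dimethyloxiran-2-yl]-3,7-dimethylnon-1-ene-3,5-diol (epimers at the secondary carbinol) | CC1(C)O[C@@H]1CC[C@H](C)CC(O)C[C@@](C)(O)C=C | intermediate
10 | 3-methylbutan-2-one | CC(C)C(C)=O | starting material
11 | 3-methylbut-1-en-2-yl trifluoromethanesulfonate | C=C(OS(=O)(=O)C(F)(F)F)C(C)C | intermediate
12 | (3E,5R,9S)-11-[(2R)-3,3-dimethyloxiran-2-yl]-5,9-dimethyl-2-(propan-2-yl)undeca-1,3-diene-5,7-diol (epimers at the secondary carbinol) | CC1(C)O[C@@H]1CC[C@H](C)CC(O)C[C@@](C)(O)/C=C/C(=C)C(C)C | intermediate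
13 | (3S,7R,8E)-1-[(2R)-3,3-dimethyloxiran-2-yl]-7-hydroxy-3,7-dimethyl-10-(propan-2-yl)undeca-8,10-dien-5-one | CC1(C)O[C@@H]1CC[C@H](C)CC(=O)C[C@@](C)(O)/C=C/C(=C)C(C)C | intermediate
14 | (3E,5R,9S,12R)-5,12-dihydroxy-5,9,13-trimethyl-2-(propan-2-yl)tetradeca-1,3,13-trien-7-one | C=C(C)[C@H](O)CC[C@H](C)CC(=O)C[C@@](C)(O)/C=C/C(=C)C(C)C | intermediate
15 | (3E,5R,9S,12R)-5,12-dihydroxy-5,9-dimethyl-12-[(2S)-2-methyloxiran-2-yl]-2-(propan-2-yl)dodeca-1,3-dien-7-one | O[C@H](CC[C@H](C)CC(=O)C[C@@](C)(O)/C=C/C(=C)C(C)C)[C@]1(C)CO1 | intermediate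
16 | (1R,4S,8R,9E)-8-hydroxy-4,8-dimethyl-1-[(2S)-2-methyloxiran-2-yl]-6-oxo-11-(propan-2-yl)dodeca-9,11-dien-1-yl acetate | CC(=O)O[C@H](CC[C@H](C)CC(=O)C[C@@](C)(O)/C=C/C(=C)C(C)C)[C@]1(C)CO1 | intermediate
17 | (2R,3R,6S,10R,11E)-2,10-dihydroxy-1-iodo-2,6,10-trimethyl-8-oxo-13-(propan-2-yl)tetradeca-11,13-dien-3-yl acetate (iodohydrin) | CC(=O)O[C@H](CC[C@H](C)CC(=O)C[C@@](C)(O)/C=C/C(=C)C(C)C)[C@@](C)(O)CI | intermediate
18 | (1S,2R,5S,9R,10E,12S)-9-hydroxy-1,5,9-trimethyl-7-oxo-12-(propan-2-yl)-15-oxabicyclo[10.2.1]pentadec-10-en-2-yl acetate | CC(=O)O[C@@H]1CC[C@H](C)CC(=O)C[C@@](C)(O)/C=C/[C@@]2(C(C)C)CC[C@]1(C)O2 | target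

**Step count and risks**

Total steps: 13. Longest linear sequence: 12 (steps 1 to 6 and 8 to 13 from compound 1).

Steps most likely to fail:

1. Step 13 (proposed new method). The primary radical may be reduced or undergo 1,5-hydrogen transfer before the slow closure of the 14-membered ring. The tertiary allylic C9 alcohol may ionize on palladium or compete as the nucleophile. The iodide relay may stall at the epoxide. Fallback with known reactions, setting out from 16 and coming back at 18: the two bonds would be made in separate operations. LiI and acetic acid in THF should open the epoxide to the iodohydrin 17, now isolated. Slow addition of Bu3SnH with AIBN to a 2 mM solution in benzene at 80 °C (tin hydride radical macrocyclization) should close the carbocycle, and hydrogen transfer to the less substituted allyl terminus C10 should give the 14-membered trisubstituted alkene (1S,2R,5S,9S)-1,9-dihydroxy-1,5,9-trimethyl-7-oxo-12-(propan-2-yl)cyclotetradec-11-en-2-yl acetate F1 (target numbering, alkene isomers). N-(Phenylseleno)phthalimide with catalytic camphorsulfonic acid in CH2Cl2 should then close the oxolane by transannular 5-exo selenoetherification (O15 to C12, selenium to C11), again with only the cis-bridged bicycle accessible, and give the selenide (1S,2R,5S,9R,12S)-9-hydroxy-1,5,9-trimethyl-7-oxo-11-(phenylselanyl)-12-(propan-2-yl)-15-oxabicyclo[10.2.1]pentadecan-2-yl acetate F2. Oxidation with H2O2 and pyridine and syn elimination of the selenoxide toward C10 (C12 carries no hydrogen) should restore the (10E) alkene and give 18.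

2. Step 8. Insertion may occur with the wrong regiochemistry at the hindered allylic alcohol, and palladium hydride may add again to the product diene. Fallback, setting out from 9 and coming back at 12: cross-metathesis of 9 with vinylboronic acid pinacol ester (second-generation Hoveyda–Grubbs catalyst, CH2Cl2, 40 °C) should give the (E)-alkenylboronate (1E,3R,7S)-9-[(2R)-3,3-dimethyloxiran-2-yl]-3,7-dimethyl-1-(4,4,5,5-tetramethyl-1,3,2-dioxaborolan-2-yl)non-1-ene-3,5-diol F3. Suzuki–Miyaura coupling of F3 with triflate 11 (Pd(PPh3)4, aq. K3PO4, THF, 50 °C) should then give 12 with the alkene geometry fixed by the boronate.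

3. Step 5. The ester may be reduced past the aldehyde oxidation level, and the epoxide may be opened by hydride if the temperature rises. Fallback, setting out from 6 and coming back at 8: LiBH4 in THF/MeOH would reduce both carbonyl groups on purpose, and K2CO3 in MeOH would remove the silyl group to give the triol (2R,6S)-8-[(2R)-3,3-dimethyloxiran-2-yl]-2,6-dimethyloctane-1,2,4-triol F4. TEMPO with PhI(OAc)2 should oxidize the primary alcohol and carry the resulting lactol on to the γ-lactone (3R)-5-{(2S)-4-[(2R)-3,3-dimethyloxiran-2-yl]-2-methylbutyl}-3-hydroxy-3-methyloxolan-2-one F5. Reduction of the lactone with i-Bu2AlH at −78 °C, which stops reliably at the lactol, should give 8.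

Further compounds
F1 | step 13 | (1S,2R,5S,9S)-1,9-dihydroxy-1,5,9-trimethyl-7-oxo-12-(propan-2-yl)cyclotetradec-11-en-2-yl acetate (alkene isomers) | CC(=O)O[C@@H]1CC[C@H](C)CC(=O)C[C@@](C)(O)CC=C(C(C)C)CC[C@]1(C)O
F2 | step 13 | (1S,2R,5S,9R,12S)-9-hydroxy-1,5,9-trimethyl-7-oxo-11-(phenylselanyl)-12-(propan-2-yl)-15-oxabicyclo[10.2.1]pentadecan-2-yl acetate (C11 epimers) | CC(=O)O[C@@H]1CC[C@H](C)CC(=O)C[C@@](C)(O)CC([Se]c3ccccc3)[C@@]2(C(C)C)CC[C@]1(C)O2
F3 | step 8 | (1E,3R,7S)-9-[(2R)-3,3-dimethyloxiran-2-yl]-3,7-dimethyl-1-(4,4,5,5-tetramethyl-1,3,2-dioxaborolan-2-yl)non-1-ene-3,5-diol (epimers at the secondary carbinol) | CC1(C)O[C@@H]1CC[C@H](C)CC(O)C[C@@](C)(O)/C=C/B1OC(C)(C)C(C)(C)O1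
F4 | step 5 | (2R,6S)-8-[(2R)-3,3-dimethyloxiran-2-yl]-2,6-dimethyloctane-1,2,4-triol (epimers at the secondary carbinol) | CC1(C)O[C@@H]1CC[C@H](C)CC(O)C[C@@](C)(O)CO
F5 | step 5 | (3R)-5-{(2S)-4-[(2R)-3,3-dimethyloxiran-2-yl]-2-methylbutyl}-3-hydroxy-3-methyloxolan-2-one (epimers at the ring carbon next to oxygen) | CC1(C)O[C@@H]1CC[C@H](C)CC2C[C@@](C)(O)C(=O)O2
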